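**Strategy.** The depside is cut at its ester bond into benzyl divarate (ring B) and a protected ring A acid. Ring A is built around the contiguous triad C2–OMe, C1–CO2H, C6–propyl: a 3-methoxybenzyne accepts a carbon nucleophile at the carbon distal to the methoxy group and leaves the anion beside it, ready for an electrophile. In one flask, a triisopropylsilyl-protected 3-fluoro-5-methoxyphenol is lithiated between F and OMe, loses LiF, takes up n-propyllithium at C6 and is carboxylated at C1, forming both ring A carbon–carbon bonds without closing a ring. Acylation of the free 4-hydroxyl of ring B and two deprotections finish the synthesis.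

Key step: step 3

Assumption: the target has no stereocentre, so no stereocontrol is needed. Ring A denotes the 4-hydroxy-2-methoxy-6-propylbenzoyl unit and ring B the divaric acid unit. Divaric acid is taken as purchasable; n-propyllithium is not and is prepared.

**Step 1**
Reactants: 1 3-fluoro-5-methoxyphenol
Product: 2 (3-fluoro-5-methoxyphenoxy)triisopropylsilane
Conditions: TIPSCl (1.1 equiv), imidazole (2 equiv), DMF, 0 °C to rt
Reagents that add atoms: triisopropylsilyl chloride, CC(C)[Si](Cl)(C(C)C)C(C)C
Why: Imidazole-promoted O-silylation of a phenol should proceed cleanly, since the phenolic oxygen is the only nucleophilic site.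

**Step 2**
Reactants: 3 1-bromopropane
Product: 4 n-propyllithium (filtered, titrated solution in Et2O)
Conditions: Li (2.2 equiv, ca. 1% Na), Et2O, −15 to −10 °C, Ar; filter, titrate
Reagents that add atoms: lithium metal, [Li]
Why: Reductive lithiation of a primary alkyl bromide with lithium metal in ether is the classical preparation of n-alkyllithiums, and slow addition at low temperature should hold back Wurtz coupling.

**Step 3**
Reactants: 2 (3-fluoro-5-methoxyphenoxy)triisopropylsilane; 4 n-propyllithium; 5 carbon dioxide
Product: 10 2-methoxy-6-propyl-4-(triisopropylsilyloxy)benzoic acid, via lithiated fluoroarene 6 (not isolated), via aryne 7 (not isolated), via propylated aryllithium 8 (not isolated), via lithium carboxylate 9 (not isolated)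
Conditions: 4 (3.0 equiv), THF/Et2O, −78 °C, 1 h; −78 to 0 °C; recool to −78 °C, CO2 (dry gas); 1 M HCl, 0 °C
Reagents that add atoms: none
Why: n-Propyllithium removes the proton flanked by fluorine and methoxy (directed ortho-metalation) to give 6, which on warming expels LiF to the aryne 7; a further equivalent of n-propyllithium adds to the former C–F carbon (the future C6 of ring A) to give aryllithium 8, and CO2 converts 8 into carboxylate 9, protonated to 10 on work-up. The closest known reaction type is the addition of alkyllithiums to 3-methoxybenzyne generated from 3-fluoroanisole followed by carboxylation, the standard entry to 6-alkylsalicylic acid ethers. No ring is closed and no stereocentre is formed. Site selectivity of the metalation rests on the doubly activated C–H between F and OMe, while the bulky, poorly coordinating triisopropylsilyloxy group shields both positions next to it. Regioselectivity of the addition rests on the methoxy group beside the triple bond: attack at the distal aryne carbon places the carbanion next to the inductively withdrawing, lithium-coordinating oxygen and is also the less hindered trajectory. Keeping n-propyllithium in excess over 8 should suppress arylation of 7 by 8, and 8 cannot undergo silyl migration because the silyloxy group is para to the lithiated carbon.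

**Step 4**
Reactants: 11 2,4-dihydroxy-6-propylbenzoic acid (divaric acid)
Product: 12 benzyl 2,4-dihydroxy-6-propylbenzoate (benzyl divarate)
Conditions: BnBr (1.05 equiv), KHCO3 (1.2 equiv), DMF, rt
Reagents that add atoms: benzyl bromide, BrCc1ccccc1
Why: KHCO3 deprotonates only the carboxylic acid, so SN2 O-alkylation of the carboxylate should give the benzyl ester with both phenols untouched, and room temperature avoids decarboxylation of the resorcylic acid.

**Step 5**
Reactants: 10 2-methoxy-6-propyl-4-(triisopropylsilyloxy)benzoic acid; 12 benzyl 2,4-dihydroxy-6-propylbenzoate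
Product: 14 benzyl 2-hydroxy-4-{[2-methoxy-6-propyl-4-(triisopropylsilyloxy)benzoyl]oxy}-6-propylbenzoate, via acid chloride 13 (not isolated)
Conditions: (COCl)2, DMF (cat.), CH2Cl2, 0 °C to rt, evaporate; then 12, Et3N, DMAP (cat.), CH2Cl2, 0 °C to rt
Reagents that add atoms: none
Why: Acid chloride formation under Vilsmeier-type catalysis followed by DMAP-catalysed esterification should acylate only the 4-hydroxyl of 12, which is the more acidic and unhindered one, whereas the 2-hydroxyl is locked in a hydrogen bond to the neighbouring benzyl ester carbonyl.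

**Step 6**
Reactants: 14 benzyl 2-hydroxy-4-{[2-methoxy-6-propyl-4-(triisopropylsilyloxy)benzoyl]oxy}-6-propylbenzoate
Product: 15 benzyl 2-hydroxy-4-[(4-hydroxy-2-methoxy-6-propylbenzoyl)oxy]-6-propylbenzoate
Conditions: Bu4NF/AcOH (1:1, 1.2 equiv), THF, 0 °C
Reagents that add atoms: none
Why: Fluoride-induced desilylation of an aryl silyl ether is fast at 0 °C, and the acetic acid buffer should protonate the phenoxide as it forms so that neither the depside ester nor the benzyl ester is attacked.

**Step 7**
Reactants: 15 benzyl 2-hydroxy-4-[(4-hydroxy-2-methoxy-6-propylbenzoyl)oxy]-6-propylbenzoate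
Product: 16 2-hydroxy-4-[(4-hydroxy-2-methoxy-6-propylbenzoyl)oxy]-6-propylbenzoic acid (target)
Conditions: H2 (1 atm), 10% Pd/C, EtOAc, rt
Reagents that add atoms: none
Why: Catalytic hydrogenolysis of the benzyl ester over Pd/C should free the carboxylic acid under neutral conditions, to which the aryl ester, the methyl ether and the phenols are inert.

**Compound list**
1 | 3-fluoro-5-methoxyphenol | COc1cc(O)cc(F)c1 | starting material
2 | (3-fluoro-5-methoxyphenoxy)triisopropylsilane | COc1cc(F)cc(O[Si](C(C)C)(C(C)C)C(C)C)c1 | intermediate
3 | 1-bromopropane | CCCBr | starting material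
4 | n-propyllithium | CCC[Li] | intermediate
5 | carbon dioxide | O=C=O | starting material
6 | [2-fluoro-6-methoxy-4-(triisopropylsilyloxy)phenyl]lithium | COc1cc(O[Si](C(C)C)(C(C)C)C(C)C)cc(F)c1[Li] | intermediate
7 | 3-methoxy-5-(triisopropylsilyloxy)benzyne | COC1=CC(O[Si](C(C)C)(C(C)C)C(C)C)=CC#C1 | intermediate
8 | [2-methoxy-6-propyl-4-(triisopropylsilyloxy)phenyl]lithium | CCCc1cc(O[Si](C(C)C)(C(C)C)C(C)C)cc(OC)c1[Li] | intermediate
9 | lithium 2-methoxy-6-propyl-4-(triisopropylsilyloxy)benzoate | CCCc1cc(O[Si](C(C)C)(C(C)C)C(C)C)cc(OC)c1C(=O)[O-].[Li+] | intermediate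
10 | 2-methoxy-6-propyl-4-(triisopropylsilyloxy)benzoic acid | CCCc1cc(O[Si](C(C)C)(C(C)C)C(C)C)cc(OC)c1C(=O)O | intermediate
11 | 2,4-dihydroxy-6-propylbenzoic acid (divaric acid) | CCCc1cc(O)cc(O)c1C(=O)O | starting material
12 | benzyl 2,4-dihydroxy-6-propylbenzoate | CCCc1cc(O)cc(O)c1C(=O)OCc1ccccc1 | intermediate
13 | 2-methoxy-6-propyl-4-(triisopropylsilyloxy)benzoyl chloride | CCCc1cc(O[Si](C(C)C)(C(C)C)C(C)C)cc(OC)c1C(=O)Cl | intermediate
14 | benzyl 2-hydroxy-4-{[2-methoxy-6-propyl-4-(triisopropylsilyloxy)benzoyl]oxy}-6-propylbenzoate | CCCc1cc(OC(=O)c2c(CCC)cc(O[Si](C(C)C)(C(C)C)C(C)C)cc2OC)cc(O)c1C(=O)OCc1ccccc1 | intermediate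
15 | benzyl 2-hydroxy-4-[(4-hydroxy-2-methoxy-6-propylbenzoyl)oxy]-6-propylbenzoate | CCCc1cc(OC(=O)c2c(CCC)cc(O)cc2OC)cc(O)c1C(=O)OCc1ccccc1 | intermediate
16 | 2-hydroxy-4-[(4-hydroxy-2-methoxy-6-propylbenzoyl)oxy]-6-propylbenzoic acid | CCCc1cc(OC(=O)c2c(CCC)cc(O)cc2OC)cc(O)c1C(=O)O | target

**Step count.** Total: 7 steps. Longest linear sequence: 5 steps (steps 1, 3, 5, 6, 7).

**Steps most likely to fail**

1. Step 3. The aryllithium 8 may compete with n-propyllithium for the aryne and give biaryls. Metalation next to the silyl ether would give the regioisomeric aryne. Protonation of 8 by the solvent before carboxylation would give the decarboxy arene. The fallback gives up the aryne and builds the same acid from the ring B ester. It sets out from compound 12. Silylation with TIPSCl and imidazole in DMF should take the free 4-hydroxyl only and give benzyl 2-hydroxy-6-propyl-4-(triisopropylsilyloxy)benzoate F1. Williamson methylation of the chelated 2-hydroxyl with MeI and K2CO3 in dry acetone at reflux should give benzyl 2-methoxy-6-propyl-4-(triisopropylsilyloxy)benzoate F2. Hydrogenolysis over Pd/C in EtOAc then cleaves the benzyl ester, and the fallback comes back to the route at compound 10.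

2. Step 5. Acylation may be slow because two ortho substituents flank the acyl carbon. That would give time for hydrolysis of the acid chloride, for over-acylation at the chelated 2-hydroxyl, or for HCl-induced loss of the silyl group. The fallback replaces the base-mediated acid chloride route by acid-mediated mixed-anhydride activation, the classical depside coupling. It sets out from compounds 10 and 12, which are stirred together in dry toluene with trifluoroacetic anhydride at 0 °C to rt. The acid should form 2-methoxy-6-propyl-4-(triisopropylsilyloxy)benzoic trifluoroacetic anhydride F3, which acylates the free 4-hydroxyl of 12 without any base. The fallback comes back to the route at compound 14.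

3. Step 6. Fluoride, or the phenoxide it liberates, may cleave or transesterify the depside aryl ester. The fallback removes silicon before the ester bond exists and swaps it for a benzyl ether, so that one hydrogenolysis frees phenol and acid together. It sets out from compound 10 and proceeds as follows:
   - Bu4NF in THF should give 4-hydroxy-2-methoxy-6-propylbenzoic acid F4.
   - BnBr (2.2 equiv) and K2CO3 in DMF should give benzyl 4-(benzyloxy)-2-methoxy-6-propylbenzoate F5.
   - Saponification with KOH in aqueous DMSO at 90 °C should give 4-(benzyloxy)-2-methoxy-6-propylbenzoic acid F6.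
   - Oxalyl chloride with catalytic DMF should convert F6 into 4-(benzyloxy)-2-methoxy-6-propylbenzoyl chloride F7, used without isolation.
   - F7 acylates compound 12 (Et3N, DMAP, CH2Cl2) to benzyl 4-{[4-(benzyloxy)-2-methoxy-6-propylbenzoyl]oxy}-2-hydroxy-6-propylbenzoate F8.
   - Hydrogenolysis of both benzyl groups over Pd/C in EtOAc brings the fallback back to the route at compound 16.

**Further compounds**
F1 | step 3 | benzyl 2-hydroxy-6-propyl-4-(triisopropylsilyloxy)benzoate | CCCc1cc(O[Si](C(C)C)(C(C)C)C(C)C)cc(O)c1C(=O)OCc1ccccc1
F2 | step 3 | benzyl 2-methoxy-6-propyl-4-(triisopropylsilyloxy)benzoate | CCCc1cc(O[Si](C(C)C)(C(C)C)C(C)C)cc(OC)c1C(=O)OCc1ccccc1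
F3 | step 5 | 2-methoxy-6-propyl-4-(triisopropylsilyloxy)benzoic trifluoroacetic anhydride | CCCc1cc(O[Si](C(C)C)(C(C)C)C(C)C)cc(OC)c1C(=O)OC(=O)C(F)(F)F
F4 | step 6 | 4-hydroxy-2-methoxy-6-propylbenzoic acid | CCCc1cc(O)cc(OC)c1C(=O)O
F5 | step 6 | benzyl 4-(benzyloxy)-2-methoxy-6-propylbenzoate | CCCc1cc(OCc2ccccc2)cc(OC)c1C(=O)OCc1ccccc1
F6 | step 6 | 4-(benzyloxy)-2-methoxy-6-propylbenzoic acid | CCCc1cc(OCc2ccccc2)cc(OC)c1C(=O)O
F7 | step 6 | 4-(benzyloxy)-2-methoxy-6-propylbenzoyl chloride | CCCc1cc(OCc2ccccc2)cc(OC)c1C(=O)Cl
F8 | step 6 | benzyl 4-{[4-(benzyloxy)-2-methoxy-6-propylbenzoyl]oxy}-2-hydroxy-6-propylbenzoate | CCCc1cc(OC(=O)c2c(CCC)cc(OCc3ccccc3)cc2OC)cc(O)c1C(=O)OCc1ccccc1
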